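## The problem

Target 26 joins three units: a 4-hydroxybenzoic acid alkylated at its 3-position, an (E)-trisubstituted alkene, and a 1,3,3-trimethyl-7-oxabicyclo[2.2.1]heptane that carries the chain at C2. The bicycle is two oxolane rings that share O7 and the bridgeheads C1 (methyl-bearing) and C4 (CH), so that C1–C6 form a cyclohexane held as a boat. Its substituted edge is crowded: C1 is fully substituted, C3 is a quaternary CMe2 carbon and C2 lies between them. SN2 displacement at C2 is therefore excluded, a C2 ketone has no enolisable neighbour, and olefination–reduction sequences would put the chain on the wrong face. Of the three stereocentres, C1 (R) and C4 (S) are tied together by the bridge, so only their absolute sense must be set; C2 (S) carries the chain exo, syn to O7, and the finished bicycle can control it if the C2–C bond is made from the open exo face; the alkene geometry is independent of all three. Rough treatment is excluded by the tertiary C1–O7 ether (ionised by acid, expelled as an alkoxide by a carbanion on C2, C5 or C6), by the ortho-allyl phenol (acid closes a chroman onto the alkene) and by the benzylic–allylic CH2. The enabling feature is that O7, flanked by C1 and C4, with C2 at the ketone level and the C3 gem-dimethyl group between them, is a five-membered carbonyl ylide (O7, C1, C2, C3, C4) whose termini C1 and C4 lack only the two-carbon bridge C5–C6. The gem-dimethyl group removes every proton by which such an ylide could quench itself.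

## Retrosynthesis

**Unmasking (26 from 25).** No skeletal bond is cut. The phenol and the acid are carried as an aryl silyl ether and a methyl ester, both of which fall to hydroxide in one operation. Acid-labile groups are ruled out because acid would add the phenol to the alkene and could ionise the C1–O7 bond. The forward step asks only for basic hydrolysis and a gentle acidification.

**Alkene–arene junction (25 from 20 and 23, through 24).** The bond between the alkene CH and the benzylic CH2 is cut, together with the bond from the other alkene carbon to its methyl group. Olefination of a methyl ketone would give both geometries, and C-alkylation of a phenoxide with an allylic halide competes with O-alkylation. Syn methylmetalation of terminal alkyne 20 fixes the E geometry by mechanism, and alkenylalane 24 couples with benzylic bromide 23 with retention. The precursor has lost the arene, the alkene stereochemistry and one carbon. The forward reaction must carbometalate regioselectively without harming the bridging ether, and couple without touching the ester or the silyl ether.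

**Alkyne (20 from 18, through 19).** The bond to the terminal alkyne carbon is cut. A one-carbon homologation of aldehyde 19, reached in the same flask from ester 18, is the shortest link between a radical acceptor and a carbometalation substrate. C2 has no adjacent carbonyl group and cannot epimerise.

**Side chain at C2 (18 from 16 and 17).** The C2–CH2 bond is cut. Polar alternatives fail here: a C2 ketone resists olefination, and hydrogenation or hydroboration of an exocyclic alkene would deliver hydrogen from the exo face and leave the chain endo. A C2 radical reverses the outcome because the new C–C bond itself forms on the exo face. The precursor is xanthate 16 of a secondary alcohol, and the three-carbon acceptor is 17. The forward reaction must add a hindered secondary radical to an acrylate faster than the radical is reduced.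

**Clearing the bridge and adjusting C2 (16 from 14, 13, 12 and 11).** No skeletal bond is cut. C5 and C6 are unfunctionalised in 26, so the two-carbon partner of the cycloaddition must carry removable activating groups. A single sulfone or a geminal pair would have to leave through a carbanion β to O7, whose endo lobe is almost antiperiplanar to the C–O7 bond, and the bridge would open. A vicinal pair leaves as two sulfinate groups and gives the C5=C6 alkene of 13 directly; hydrogenation then gives 14. The C2 ketone of 11 is reduced first (12), because an α-alkoxy ketone would not survive the electron-transfer conditions.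

**The bicycle (11 from 8 and 9, through 10).** The O7–C1, C1–C6 and C4–C5 bonds are cut. Cutting only the ether bridge would leave a cyclohexane whose three contiguous substituted carbons must be built first. Cutting the bridge and the C5–C6 unit together reduces the bicycle to the acyclic five-carbon diazo keto aldehyde 8, which has no stereocentre, and the symmetrical alkene 9. The forward reaction must turn the diazo carbon into C1 of ylide 10 faster than the methyl carbenoid rearranges, and must add 10 to 9 on one face.

**Diazo keto aldehyde (8 from 7, 6, 4, 3, 2 and 1).** The C1–C2 bond region is assembled by adding an ethyl group to the ester carbon of 1 (through 2, 3 and 4). The diazo group is then transferred to the only enolisable carbon (through 5 to 6), and the aldehyde is revealed last (7, then 8) because it would not survive enolate chemistry. Every step is a standard functional-group operation on a non-enolisable, quaternary-substituted chain.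

**Aryl fragment (23 from 22 and 21).** The benzylic C–Br bond is traced to the methyl group of 21. Radical bromination of the silyl ether 22 avoids a benzylic alkoxide next to an aryl silyl ether, which could shift the silyl group.

## Roads not taken

**Alternative 1:** The C2–C3 bond is cut. A cis-2,5-disubstituted oxolane A1 already holds O7, C1 with its methyl group and C4. An iron hydride, generated in situ from an iron precatalyst and a silane, would convert the isopropenyl group on C4 into the tertiary C3 radical. That radical would add to the β-carbon (C2) of the enoate on C1 and close the carbocycle, giving ester A2.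
- Merits: both ring stereocentres come preset from a terpene-like oxolane, the most hindered bond (quaternary C3 to C2) is made by a radical, and the core is reached in far fewer steps than in the chosen plan, without diazo chemistry or asymmetric catalysis.
- Weak points: two arms on a five-membered ring must bend into a strained bicycle, in competition with simple reduction of the alkene. Only the cis isomer of A1 can close, and it must be obtained as a single enantiomer. C2 is created in the ring-forming step itself, where the enoate rotamer and not a rigid framework decides between exo and endo. A2 is one carbon short of 18 and needs a longer chain extension to reach 20.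
- Comparison: this road is shorter to the core. The chosen plan sets against it that C2 is fixed only after the bicycle exists, by a face selection that is well understood.

**Alternative 2:** The O7–C1 bond and the bond from C2 to its first chain carbon are cut. The palladium alkoxide of cyclohexenol A3, formed with a phosphine-ligated zerovalent palladium catalyst, a vinyl halide and a strong base, would insert the C1=C2 alkene syn and then eliminate reductively to give A4.
- Merits: A3 is a simple monocyclic alcohol with one stereocentre, from which C1, C2 and C4 all follow. Syn delivery of oxygen and carbon places the vinyl group exo, as required. The vinyl group is a direct handle for hydroboration and sp3–sp2 coupling, so the whole synthesis would be clearly shorter than the chosen one.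
- Weak points: the insertion must occur transannularly on a trisubstituted alkene, create the fully substituted C1–O bond and place palladium on C2 between two quaternary carbons. Reactions of this type are reliable for terminal and 1,2-disubstituted alkenes in acyclic hydroxy alkenes. Oxidation of the alkoxide by β-hydride elimination and Heck-type vinylation compete.
- Comparison: this road is better in step economy and avoids a diazo compound. The chosen plan sets against it that the C1–O7 bond is made from a carbenoid that is already on C1, with no insertion into a hindered alkene.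

**Alternative 3:** The C1–C2 and C3–C4 bonds are cut. 2-Methylfuran A5 and the strained alkylidene ester A6 would combine under a chiral oxazaborolidinium Lewis acid to give the oxanorbornene A7. Hydrogenation and hydrogenolysis of the spiro cyclopropane would later reveal the gem-dimethyl group.
- Merits: two simple partners, one catalytic asymmetric step for C1, C4 and C2, and the shortest access to the bicycle of all four plans.
- Weak points: A6 is a β,β-disubstituted dienophile, much less reactive than an acrylate despite its strain, and furan adducts revert. The required regiochemistry joins the two most hindered carbons. The endo ester of A7 has the wrong configuration at C2 and must be epimerised. Hydrogenolysis must cleave only the distal cyclopropane bond, under conditions that threaten the allylic and tertiary C–O bonds. The C2 substituent is a one-carbon ester, three carbons short of the alkyne stage 20.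
- Comparison: this road is better in the number of steps to the bicycle. The chosen plan sets against it a cycloaddition that is irreversible, a gem-dimethyl group present from the start, and a C2 handle (the ketone) that leads to the chain in the correct configuration.

Key step: step 7

Assumption: the sense of induction of the tert-leucinate catalyst in step 7 cannot be predicted; the S ligand is written, and its mirror image is to be used if the adduct proves to be the antipode.

Step 1
Reactants: 1 methyl 3-hydroxy-2,2-dimethylpropanoate
Product: 2 methyl 3-[(tert-butyldimethylsilyl)oxy]-2,2-dimethylpropanoate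
Conditions: TBSCl, imidazole, DMF, 0 °C → rt
Reagents that add atoms: tert-butyldimethylsilyl chloride, CC(C)(C)[Si](C)(C)Cl
Why: Silylation of an unhindered primary alcohol; the silyl ether masks the future aldehyde carbon C4 through the organometallic and diazo-transfer steps.

Step 2
Reactants: 2 methyl 3-[(tert-butyldimethylsilyl)oxy]-2,2-dimethylpropanoate
Product: 3 3-[(tert-butyldimethylsilyl)oxy]-N-methoxy-N,2,2-trimethylpropanamide
Conditions: MeNH(OMe)·HCl, i-PrMgCl, THF, −20 °C → rt
Reagents that add atoms: N,O-dimethylhydroxylamine hydrochloride, CNOC.Cl
Why: Weinreb amide formation from an ester through the chloromagnesium amide; the ester has no α-hydrogen, so enolisation cannot compete, and the amide stops the next addition at the ketone.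

Step 3
Reactants: 3 3-[(tert-butyldimethylsilyl)oxy]-N-methoxy-N,2,2-trimethylpropanamide
Product: 4 1-[(tert-butyldimethylsilyl)oxy]-2,2-dimethylpentan-3-one
Conditions: EtMgBr, THF, 0 °C → rt
Reagents that add atoms: ethylmagnesium bromide, CC[Mg]Br
Why: Grignard addition to a Weinreb amide; the chelated tetrahedral adduct collapses only on work-up, so the ethyl ketone (C2 with the future C1 and its methyl group) forms without over-addition.

Step 4
Reactants: 4 1-[(tert-butyldimethylsilyl)oxy]-2,2-dimethylpentan-3-one
Product: 6 1-[(tert-butyldimethylsilyl)oxy]-4-diazo-2,2-dimethylpentan-3-one, via trifluoroacetyl diketone 5 (not isolated)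
Conditions: LiN(SiMe3)2, THF, −78 °C; CF3CO2CH2CF3; then 4-acetamidobenzenesulfonyl azide, Et3N, H2O, MeCN, rt
Reagents that add atoms: 4-acetamidobenzenesulfonyl azide, CC(=O)Nc1ccc(cc1)S(=O)(=O)N=[N+]=[N-]; 2,2,2-trifluoroethyl trifluoroacetate, O=C(OCC(F)(F)F)C(F)(F)F (its acyl group is carried only by 5)
Why: Detrifluoroacetylative diazo transfer; the ethyl CH2 is the only enolisable position, C-acylation activates it, and the sulfonyl azide then transfers N2 with loss of the more electrophilic trifluoroacetyl group.

Step 5
Reactants: 6 1-[(tert-butyldimethylsilyl)oxy]-4-diazo-2,2-dimethylpentan-3-one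
Product: 7 4-diazo-1-hydroxy-2,2-dimethylpentan-3-one
Conditions: Et3N·3HF, THF, rt
Reagents that add atoms: none
Why: Fluoride-mediated desilylation under nearly neutral conditions, which an acceptor-stabilised diazo ketone tolerates; a basic fluoride source is avoided because the β-hydroxy ketone could lose formaldehyde by retro-aldol cleavage.

Step 6
Reactants: 7 4-diazo-1-hydroxy-2,2-dimethylpentan-3-one
Product: 8 4-diazo-2,2-dimethyl-3-oxopentanal
Conditions: Dess–Martin periodinane, NaHCO3, CH2Cl2, 0 °C
Reagents that add atoms: none
Why: Dess–Martin oxidation of a primary alcohol; the buffered reagent is compatible with α-diazo ketones, and the aldehyde cannot enolise because C3 is quaternary.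

Step 7
Reactants: 8 4-diazo-2,2-dimethyl-3-oxopentanal; 9 (E)-1,2-bis(phenylsulfonyl)ethene
Product: 11 (1S,4R)-1,3,3-trimethyl-5,6-bis(phenylsulfonyl)-7-oxabicyclo[2.2.1]heptan-2-one (sulfonyl groups trans), via carbonyl ylide 10 (not isolated)
Conditions: Rh2(S-PTTL)4 (dirhodium tetrakis[N-phthaloyl-(S)-tert-leucinate], 1 mol%), 9 (1.5 equiv), CH2Cl2, 0 °C, slow addition of 8
Reagents that add atoms: none
Why: Proposed new method: a carbonyl ylide (3+2) cycloaddition in which the carbenoid carbon bears a methyl group and the ylide must stay on a chiral dirhodium carboxylate; the closest known reactions are the Rh2(OAc)4-catalysed ylide formation and cycloaddition of gem-dimethyl-blocked 1-diazo-2,4-dicarbonyl compounds with an unsubstituted diazo carbon, and the enantioselective cycloadditions of six-membered carbonyl ylides under N-phthaloyl amino acid dirhodium catalysts. Loss of N2 gives the rhodium carbenoid at C1, whose carbon is attacked by a lone pair of the aldehyde oxygen; this closes the oxolan-3-one ring through O7–C1 (five-membered closure onto the exocyclic Rh=C bond, made easy by the short C2–C3–C4 tether) and gives ylide 10. The ylide, enolate-like at C1 and oxocarbenium-like at C4, adds suprafacially across its termini to the electron-poor alkene 9 (dipole HOMO, alkene LUMO), forming C1–C6 and C4–C5 and so closing the second oxolane ring and with it the cyclohexane. C1 and C4 arise together and are fixed relative to each other by the bridge, so the only element to control is the face of the planar ylide that meets 9; the chiral carboxylate wall sets it for as long as rhodium stays associated with C1. C5 and C6 are formed trans by stereospecific addition to the E alkene; their exo/endo sense is not controlled and does not matter, since both centres vanish in step 9. The step needs chemoselectivity for ylide formation over the 1,2-hydride shift of the methyl carbenoid, which the intramolecular five-ring capture by the aldehyde, the low migratory aptitude of a primary C–H bond, the bulky tert-leucinate ligands and the low temperature should secure. It also needs the ylide to persist, which the C3 gem-dimethyl group secures by removing every transferable proton, while slow addition of 8 into excess 9 keeps the ylide from adding to the aldehyde of a second molecule of 8.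

Step 8
Reactants: 11 (1S,4R)-1,3,3-trimethyl-5,6-bis(phenylsulfonyl)-7-oxabicyclo[2.2.1]heptan-2-one
Product: 12 (1S,2R,4R)-1,3,3-trimethyl-5,6-bis(phenylsulfonyl)-7-oxabicyclo[2.2.1]heptan-2-ol (2-endo alcohol)
Conditions: i-Bu2AlH, CH2Cl2, −78 °C
Reagents that add atoms: none
Why: Hydride reduction of a hindered ketone by a Lewis-acidic, non-basic aluminium hydride, chosen because basic hydrides could eliminate benzenesulfinic acid from the vicinal disulfone. Attack past the small O7 bridge (exo face) should give the endo alcohol, whose configuration is erased in step 12. The reduction also removes the α-alkoxy ketone, which would not survive the electron transfer of step 9.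

Step 9
Reactants: 12 (1S,2R,4R)-1,3,3-trimethyl-5,6-bis(phenylsulfonyl)-7-oxabicyclo[2.2.1]heptan-2-ol
Product: 13 (1R,2R,4S)-1,3,3-trimethyl-7-oxabicyclo[2.2.1]hept-5-en-2-ol
Conditions: 6% Na(Hg), Na2HPO4, MeOH–THF, −20 °C
Reagents that add atoms: none
Why: Reductive elimination of a vicinal bis-sulfone (alkyne-equivalent use of 9). Electron transfer expels one sulfinate, and the β-sulfonyl radical or carbanion loses the second sulfonyl group faster than it could expel the bridging alkoxide O7, so the C5=C6 alkene forms without a free carbanion β to the ether.

Step 10
Reactants: 13 (1R,2R,4S)-1,3,3-trimethyl-7-oxabicyclo[2.2.1]hept-5-en-2-ol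
Product: 14 (1R,2R,4S)-1,3,3-trimethyl-7-oxabicyclo[2.2.1]heptan-2-ol
Conditions: H2 (1 atm), Pd/C, EtOAc, rt
Reagents that add atoms: none
Why: Catalytic hydrogenation of the strained C5=C6 alkene; it must be saturated before step 12 because a C2 radical would otherwise cyclise onto it (homoallyl–cyclopropylcarbinyl rearrangement).

Step 11
Reactants: 14 (1R,2R,4S)-1,3,3-trimethyl-7-oxabicyclo[2.2.1]heptan-2-ol
Product: 16 O-[(1R,2R,4S)-1,3,3-trimethyl-7-oxabicyclo[2.2.1]heptan-2-yl] S-methyl carbonodithioate, via sodium xanthate salt 15 (not isolated)
Conditions: NaH, THF, 0 °C → rt; CS2; MeI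
Reagents that add atoms: carbon disulfide, S=C=S; iodomethane, CI; sodium hydride, [Na+].[H-] (sodium only in 15)
Why: Xanthate formation through the alkoxide, which adds to the small electrophile CS2 even between two quaternary carbons; the xanthate cannot undergo Chugaev elimination because neither C1 nor C3 carries hydrogen.

Step 12
Reactants: 16 O-[(1R,2R,4S)-1,3,3-trimethyl-7-oxabicyclo[2.2.1]heptan-2-yl] S-methyl carbonodithioate; 17 methyl acrylate
Product: 18 methyl 3-[(1R,2S,4S)-1,3,3-trimethyl-7-oxabicyclo[2.2.1]heptan-2-yl]propanoate
Conditions: (Me3Si)3SiH (slow addition), AIBN, 17 (excess), toluene, 85 °C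
Reagents that add atoms: none
Why: Deoxygenative radical conjugate addition (Barton–McCombie radical generation followed by Giese addition); the nucleophilic C2 radical adds to the acrylate and the adduct radical is reduced by the silane. The C2 stereocentre is set by the bicycle: the acrylate meets the planar radical on the exo face, past the small oxygen bridge, and not on the endo face screened by the C5–C6 bridge, so the chain ends exo as in 26.

Step 13
Reactants: 18 methyl 3-[(1R,2S,4S)-1,3,3-trimethyl-7-oxabicyclo[2.2.1]heptan-2-yl]propanoate
Product: 20 (1R,2S,4S)-2-(but-3-yn-1-yl)-1,3,3-trimethyl-7-oxabicyclo[2.2.1]heptane, via aldehyde 19 (not isolated)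
Conditions: i-Bu2AlH, CH2Cl2, −78 °C; then MeOH, K2CO3, dimethyl (1-diazo-2-oxopropyl)phosphonate, −78 °C → rt
Reagents that add atoms: dimethyl (1-diazo-2-oxopropyl)phosphonate, CC(=O)C(=[N+]=[N-])P(=O)(OC)OC
Why: One-pot partial reduction of the ester and Seyferth–Gilbert homologation in the Ohira–Bestmann variant; the aluminium hemiacetal releases aldehyde 19 only when methanol is added, and the diazomethylphosphonate anion formed in the flask converts it into the terminal alkyne under carbonate base.

Step 14
Reactants: 21 methyl 4-hydroxy-3-methylbenzoate
Product: 22 methyl 4-[(tert-butyldimethylsilyl)oxy]-3-methylbenzoate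
Conditions: TBSCl, imidazole, DMF, rt
Reagents that add atoms: tert-butyldimethylsilyl chloride, CC(C)(C)[Si](C)(C)Cl
Why: Phenol silylation; the aryl silyl ether tolerates radical bromination and the organoalane–palladium step and falls in the final basic hydrolysis, so no acid is needed at the end.

Step 15
Reactants: 22 methyl 4-[(tert-butyldimethylsilyl)oxy]-3-methylbenzoate
Product: 23 methyl 3-(bromomethyl)-4-[(tert-butyldimethylsilyl)oxy]benzoate
Conditions: NBS, AIBN, PhCF3, 80 °C
Reagents that add atoms: N-bromosuccinimide, O=C1CCC(=O)N1Br
Why: Wohl–Ziegler benzylic bromination; the aryl methyl group holds the only benzylic C–H bonds and the ester-deactivated ring resists electrophilic bromination.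

Step 16
Reactants: 20 (1R,2S,4S)-2-(but-3-yn-1-yl)-1,3,3-trimethyl-7-oxabicyclo[2.2.1]heptane; 23 methyl 3-(bromomethyl)-4-[(tert-butyldimethylsilyl)oxy]benzoate
Product: 25 methyl 4-[(tert-butyldimethylsilyl)oxy]-3-{(2E)-3-methyl-5-[(1R,2S,4S)-1,3,3-trimethyl-7-oxabicyclo[2.2.1]heptan-2-yl]pent-2-en-1-yl}benzoate, via alkenylalane 24 (not isolated)
Conditions: Me3Al, Cp2ZrCl2 (cat.), ClCH2CH2Cl, 0 °C → rt; volatiles removed; then 23, Pd(PPh3)4 (cat.), THF, rt
Reagents that add atoms: trimethylaluminium, C[Al](C)C
Why: Zirconium-catalysed methylalumination of the terminal alkyne (syn addition, methyl to the internal carbon) followed by palladium-catalysed alkenyl–benzyl cross-coupling of the Negishi type with retention of alkene geometry; this fixes the E trisubstituted alkene and joins the two fragments in one operation.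

Step 17
Reactants: 25 methyl 4-[(tert-butyldimethylsilyl)oxy]-3-{(2E)-3-methyl-5-[(1R,2S,4S)-1,3,3-trimethyl-7-oxabicyclo[2.2.1]heptan-2-yl]pent-2-en-1-yl}benzoate
Product: 26 4-hydroxy-3-{(2E)-3-methyl-5-[(1R,2S,4S)-1,3,3-trimethyl-7-oxabicyclo[2.2.1]heptan-2-yl]pent-2-en-1-yl}benzoic acid
Conditions: LiOH, THF–MeOH–H2O, 50 °C; then cold dilute HCl to pH 4
Reagents that add atoms: lithium hydroxide, [Li+].[OH-] (supplies the hydroxyl oxygen of the carboxylic acid)
Why: Saponification of the methyl benzoate with concurrent cleavage of the base-labile aryl silyl ether; the alkene, the bridging ether and all stereocentres are inert to hydroxide, and the mild acidification avoids chroman formation.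

## Compound list

1 | methyl 3-hydroxy-2,2-dimethylpropanoate | COC(=O)C(C)(C)CO | starting material
2 | methyl 3-[(tert-butyldimethylsilyl)oxy]-2,2-dimethylpropanoate | COC(=O)C(C)(C)CO[Si](C)(C)C(C)(C)C | intermediate
3 | 3-[(tert-butyldimethylsilyl)oxy]-N-methoxy-N,2,2-trimethylpropanamide | CON(C)C(=O)C(C)(C)CO[Si](C)(C)C(C)(C)C | intermediate
4 | 1-[(tert-butyldimethylsilyl)oxy]-2,2-dimethylpentan-3-one | CCC(=O)C(C)(C)CO[Si](C)(C)C(C)(C)C | intermediate
5 | 6-[(tert-butyldimethylsilyl)oxy]-1,1,1-trifluoro-3,5,5-trimethylhexane-2,4-dione | CC(C(=O)C(F)(F)F)C(=O)C(C)(C)CO[Si](C)(C)C(C)(C)C | intermediate (not isolated)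
6 | 1-[(tert-butyldimethylsilyl)oxy]-4-diazo-2,2-dimethylpentan-3-one | CC(=[N+]=[N-])C(=O)C(C)(C)CO[Si](C)(C)C(C)(C)C | intermediate
7 | 4-diazo-1-hydroxy-2,2-dimethylpentan-3-one | CC(=[N+]=[N-])C(=O)C(C)(C)CO | intermediate
8 | 4-diazo-2,2-dimethyl-3-oxopentanal | CC(=[N+]=[N-])C(=O)C(C)(C)C=O | intermediate
9 | (E)-1,2-bis(phenylsulfonyl)ethene | O=S(=O)(/C=C/S(=O)(=O)c1ccccc1)c1ccccc1 | starting material
10 | 2,4,4-trimethyl-3-oxo-3,4-dihydro-2H-furan-1-ium-2-ide (cyclic carbonyl ylide, rhodium-associated) | C[C-]1[O+]=CC(C)(C)C1=O | intermediate (not isolated)
11 | (1S,4R)-1,3,3-trimethyl-5,6-bis(phenylsulfonyl)-7-oxabicyclo[2.2.1]heptan-2-one; sulfonyl groups trans, both trans isomers (5-exo,6-endo and 5-endo,6-exo); bridgeheads arranged as in 26, the descriptors differ only because the sulfonyl-bearing carbons change the CIP ranking | O=C1C(C)(C)[C@@H]2C(S(=O)(=O)c3ccccc3)C(S(=O)(=O)c3ccccc3)[C@@]1(C)O2 | intermediate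
12 | (1S,2R,4R)-1,3,3-trimethyl-5,6-bis(phenylsulfonyl)-7-oxabicyclo[2.2.1]heptan-2-ol; 2-endo alcohol, sulfonyl groups trans | O[C@@H]1C(C)(C)[C@@H]2C(S(=O)(=O)c3ccccc3)C(S(=O)(=O)c3ccccc3)[C@@]1(C)O2 | intermediate
13 | (1R,2R,4S)-1,3,3-trimethyl-7-oxabicyclo[2.2.1]hept-5-en-2-ol (2-endo alcohol) | O[C@@H]1C(C)(C)[C@@H]2C=C[C@@]1(C)O2 | intermediate
14 | (1R,2R,4S)-1,3,3-trimethyl-7-oxabicyclo[2.2.1]heptan-2-ol (2-endo alcohol) | O[C@@H]1C(C)(C)[C@@H]2CC[C@@]1(C)O2 | intermediate
15 | sodium O-[(1R,2R,4S)-1,3,3-trimethyl-7-oxabicyclo[2.2.1]heptan-2-yl] carbonodithioate | [Na+].[S-]C(=S)O[C@@H]1C(C)(C)[C@@H]2CC[C@@]1(C)O2 | intermediate (not isolated)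
16 | O-[(1R,2R,4S)-1,3,3-trimethyl-7-oxabicyclo[2.2.1]heptan-2-yl] S-methyl carbonodithioate | CSC(=S)O[C@@H]1C(C)(C)[C@@H]2CC[C@@]1(C)O2 | intermediate
17 | methyl acrylate | C=CC(=O)OC | starting material
18 | methyl 3-[(1R,2S,4S)-1,3,3-trimethyl-7-oxabicyclo[2.2.1]heptan-2-yl]propanoate (chain exo) | COC(=O)CC[C@H]1C(C)(C)[C@@H]2CC[C@@]1(C)O2 | intermediate
19 | 3-[(1R,2S,4S)-1,3,3-trimethyl-7-oxabicyclo[2.2.1]heptan-2-yl]propanal | O=CCC[C@H]1C(C)(C)[C@@H]2CC[C@@]1(C)O2 | intermediate (not isolated)
20 | (1R,2S,4S)-2-(but-3-yn-1-yl)-1,3,3-trimethyl-7-oxabicyclo[2.2.1]heptane | C#CCC[C@H]1C(C)(C)[C@@H]2CC[C@@]1(C)O2 | intermediate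
21 | methyl 4-hydroxy-3-methylbenzoate | COC(=O)c1ccc(O)c(C)c1 | starting material
22 | methyl 4-[(tert-butyldimethylsilyl)oxy]-3-methylbenzoate | COC(=O)c1ccc(O[Si](C)(C)C(C)(C)C)c(C)c1 | intermediate
23 | methyl 3-(bromomethyl)-4-[(tert-butyldimethylsilyl)oxy]benzoate | COC(=O)c1ccc(O[Si](C)(C)C(C)(C)C)c(CBr)c1 | intermediate
24 | dimethyl{(1E)-2-methyl-4-[(1R,2S,4S)-1,3,3-trimethyl-7-oxabicyclo[2.2.1]heptan-2-yl]but-1-en-1-yl}alumane | C/C(=C\[Al](C)C)CC[C@H]1C(C)(C)[C@@H]2CC[C@@]1(C)O2 | intermediate (not isolated)
25 | methyl 4-[(tert-butyldimethylsilyl)oxy]-3-{(2E)-3-methyl-5-[(1R,2S,4S)-1,3,3-trimethyl-7-oxabicyclo[2.2.1]heptan-2-yl]pent-2-en-1-yl}benzoate | C/C(=C\Cc1cc(C(=O)OC)ccc1O[Si](C)(C)C(C)(C)C)CC[C@H]1C(C)(C)[C@@H]2CC[C@@]1(C)O2 | intermediate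
26 | 4-hydroxy-3-{(2E)-3-methyl-5-[(1R,2S,4S)-1,3,3-trimethyl-7-oxabicyclo[2.2.1]heptan-2-yl]pent-2-en-1-yl}benzoic acid | C/C(=C\Cc1cc(C(=O)O)ccc1O)CC[C@H]1C(C)(C)[C@@H]2CC[C@@]1(C)O2 | target

## Step count and least certain steps

Total step count: 17. Longest linear sequence: 15 steps (steps 1–13, 16 and 17); steps 14 and 15 prepare the aryl fragment.

**Step 7 (key step, proposed new method).** The methyl-substituted carbenoid may undergo a 1,2-hydride shift to an enone before the aldehyde oxygen captures it. If the ylide does form, it may leave rhodium before it meets 9, and enantiofacial selection is then lost. Both failures stem from the absence of an acceptor group on C1 other than the ketone.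

The fallback gives up the cycloaddition and uses known chemistry only. Of the numbered compounds it uses only methyl acrylate 17, from which it sets out together with commercial 4-methylcyclohex-2-en-1-one, and it comes back to the route at ester 18. Deconjugative double methylation of the enone (KOt-Bu, MeI, t-BuOH) gives 2,2,4-trimethylcyclohex-3-en-1-one F1. Oxazaborolidine-catalysed borane reduction (R-configured methyl CBS catalyst, BH3·SMe2; the enantiomer is chosen by analogy with tert-alkyl ketones) gives (1S)-2,2,4-trimethylcyclohex-3-en-1-ol F2. Hydroxyl-directed epoxidation (VO(acac)2, t-BuOOH) gives the cis-epoxy alcohol (1S,3S,6R)-2,2,6-trimethyl-7-oxabicyclo[4.1.0]heptan-3-ol F3. Catalytic TsOH then lets the hydroxyl group open the epoxide across the ring at the methyl-bearing carbon, a transannular epoxy-alcohol cyclisation of the kind long used to make 2-hydroxy-1,4-cineoles, and gives the exo alcohol (1R,2S,4S)-1,3,3-trimethyl-7-oxabicyclo[2.2.1]heptan-2-ol F4, the C2 epimer of 14. Its xanthate O-[(1R,2S,4S)-1,3,3-trimethyl-7-oxabicyclo[2.2.1]heptan-2-yl] S-methyl carbonodithioate F5 (NaH, CS2, MeI) is treated with 17 under the conditions of step 12, where the same C2 radical forms, and gives 18. This sequence is shorter than steps 1–11 and is held in reserve only because it abandons the cycloaddition on which the plan rests.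

**Step 8.** Elimination of benzenesulfinic acid from the vicinal disulfone, by the aluminium alkoxide or on work-up, may compete with the slow hydride transfer to a ketone between two quaternary carbons. The resulting vinyl sulfone would later be reduced through a carbanion β to O7, and the bridge would open.

The fallback sets out from 11 and comes back at 14 with the order of events changed. Buffered Na(Hg) is applied to 11 itself, since the vicinal disulfone should accept an electron far more readily than an aliphatic ketone, and gives (1R,4S)-1,3,3-trimethyl-7-oxabicyclo[2.2.1]hept-5-en-2-one F6. Hydrogenation over Pd/C gives (1R,4S)-1,3,3-trimethyl-7-oxabicyclo[2.2.1]heptan-2-one F7, which carries no base-sensitive group and is reduced with NaBH4 in MeOH to 14.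

**Step 12.** Premature hydrogen transfer from the silane to the C2 radical (plain deoxygenation) and telomerisation of the acrylate may prevail, because a radical flanked by two quaternary carbons adds slowly.

The fallback sets out from 16 and comes back at aldehyde 19. Radical allylation of 16 with allyltributylstannane and AIBN (Keck allylation), which involves no hydride donor, gives (1R,2S,4S)-1,3,3-trimethyl-2-(prop-2-en-1-yl)-7-oxabicyclo[2.2.1]heptane F8 with the same exo selection. Hydroboration with 9-BBN and oxidative work-up (NaOH, H2O2) gives 3-[(1R,2S,4S)-1,3,3-trimethyl-7-oxabicyclo[2.2.1]heptan-2-yl]propan-1-ol F9. Dess–Martin oxidation gives 19, here isolated, which is homologated with the Ohira–Bestmann reagent as in the second half of step 13 to give 20.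

**Step 16.** In the coupling stage, residual methylalane may transfer methyl to the benzylic bromide or attack the benzoate, and oxidative addition of the ortho-silyloxy benzyl bromide may be slow. The alkenylalane would then be protonated on work-up instead of coupled.

The fallback sets out from 20 (through alane 24) and comes back at 25 with the polarity of the coupling reversed. Alane 24 is quenched with I2 to give the alkenyl iodide (1R,2S,4S)-2-[(3E)-4-iodo-3-methylbut-3-en-1-yl]-1,3,3-trimethyl-7-oxabicyclo[2.2.1]heptane F10. Bromide 23 is converted with Zn and LiCl in THF into the benzylic zinc reagent {2-[(tert-butyldimethylsilyl)oxy]-5-(methoxycarbonyl)phenyl}methylzinc bromide F11. Negishi coupling of F10 with F11 under Pd(PPh3)4 gives 25.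

## Further compounds

F1 | step 7 | 2,2,4-trimethylcyclohex-3-en-1-one | CC1=CC(C)(C)C(=O)CC1
F2 | step 7 | (1S)-2,2,4-trimethylcyclohex-3-en-1-ol | CC1=CC(C)(C)[C@@H](O)CC1
F3 | step 7 | (1S,3S,6R)-2,2,6-trimethyl-7-oxabicyclo[4.1.0]heptan-3-ol (epoxide cis to hydroxyl) | C[C@@]12CC[C@H](O)C(C)(C)[C@@H]1O2
F4 | step 7 | (1R,2S,4S)-1,3,3-trimethyl-7-oxabicyclo[2.2.1]heptan-2-ol (2-exo alcohol) | O[C@H]1C(C)(C)[C@@H]2CC[C@@]1(C)O2
F5 | step 7 | O-[(1R,2S,4S)-1,3,3-trimethyl-7-oxabicyclo[2.2.1]heptan-2-yl] S-methyl carbonodithioate | CSC(=S)O[C@H]1C(C)(C)[C@@H]2CC[C@@]1(C)O2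
F6 | step 8 | (1R,4S)-1,3,3-trimethyl-7-oxabicyclo[2.2.1]hept-5-en-2-one | O=C1C(C)(C)[C@@H]2C=C[C@@]1(C)O2
F7 | step 8 | (1R,4S)-1,3,3-trimethyl-7-oxabicyclo[2.2.1]heptan-2-one | O=C1C(C)(C)[C@@H]2CC[C@@]1(C)O2
F8 | step 12 | (1R,2S,4S)-1,3,3-trimethyl-2-(prop-2-en-1-yl)-7-oxabicyclo[2.2.1]heptane | C=CC[C@H]1C(C)(C)[C@@H]2CC[C@@]1(C)O2
F9 | step 12 | 3-[(1R,2S,4S)-1,3,3-trimethyl-7-oxabicyclo[2.2.1]heptan-2-yl]propan-1-ol | OCCC[C@H]1C(C)(C)[C@@H]2CC[C@@]1(C)O2
F10 | step 16 | (1R,2S,4S)-2-[(3E)-4-iodo-3-methylbut-3-en-1-yl]-1,3,3-trimethyl-7-oxabicyclo[2.2.1]heptane | C/C(=C\I)CC[C@H]1C(C)(C)[C@@H]2CC[C@@]1(C)O2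
F11 | step 16 | {2-[(tert-butyldimethylsilyl)oxy]-5-(methoxycarbonyl)phenyl}methylzinc bromide | COC(=O)c1ccc(O[Si](C)(C)C(C)(C)C)c(C[Zn]Br)c1
A1 | alternative 1 | methyl (2E)-3-[(2R,5S)-2-methyl-5-(prop-1-en-2-yl)oxolan-2-yl]prop-2-enoate | COC(=O)/C=C/[C@@]1(C)CC[C@H](O1)C(C)=C
A2 | alternative 1 | methyl 2-[(1R,2S,4S)-1,3,3-trimethyl-7-oxabicyclo[2.2.1]heptan-2-yl]acetate | COC(=O)C[C@H]1C(C)(C)[C@@H]2CC[C@@]1(C)O2
A3 | alternative 2 | (1S)-2,2,4-trimethylcyclohex-3-en-1-ol | CC1=CC(C)(C)[C@@H](O)CC1
A4 | alternative 2 | (1R,2S,4S)-2-ethenyl-1,3,3-trimethyl-7-oxabicyclo[2.2.1]heptane | C=C[C@H]1C(C)(C)[C@@H]2CC[C@@]1(C)O2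
A5 | alternative 3 | 2-methylfuran | Cc1ccco1
A6 | alternative 3 | 2,2,2-trifluoroethyl 2-cyclopropylideneacetate | O=C(OCC(F)(F)F)C=C1CC1
A7 | alternative 3 | 2,2,2-trifluoroethyl 1-methylspiro[7-oxabicyclo[2.2.1]hept-5-ene-3,1'-cyclopropane]-2-carboxylate (endo ester, bridgeheads as in 26) | O=C(OCC(F)(F)F)[C@@H]1C3(CC3)[C@@H]2C=C[C@@]1(C)O2
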